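**Plan**
- Retrosynthetic cuts: first the acetate C–O bond and the four O–benzyl bonds; then the phloroglucinol ring bond between the acyl-bearing carbon and a neighbouring C–OH carbon, which unfolds the ring into a methyl 3,5,7-trioxoheptadecanoate; then C6–C7 of that chain; last the aryl–CH2 bond at C2 of the resorcinol.
- Enabling feature: in the 2,4,6-trihydroxyphenyl ketone the six ring carbons alternate C–OH and C–H and carry one exocyclic C=O. This is a folded tetraketide, so C1–C6 of a 3,5,7-triketo ester map onto the ring and C7 onto the ketone.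
- Forward: the resorcinol diether is iodinated at C2 and joined to a C11 ester chain by B-alkyl Suzuki coupling. The ester acylates the trianion of methyl 3,5-dioxohexanoate, and magnesium methoxide closes the only ring made in the route.
- Finish: the three new phenols are benzylated, MOM is exchanged for acetyl on the resorcinol, and all four benzyl ethers are hydrogenolysed.
- Stereochemistry: the target has no stereocentre and no stereogenic double bond, so nothing has to be set.

Key step: step 5

Remark: the target is achiral, so its constitution alone meets the "single enantiomer" requirement; the polycarbonyl intermediates are drawn as keto tautomers although they should exist largely as enols.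

**Step 1**
Reactants: 1 3-(benzyloxy)phenol
Product: 2 1-(benzyloxy)-3-(methoxymethoxy)benzene
Conditions: MOMCl, iPr2NEt, CH2Cl2, 0 °C → rt
Reagents that add atoms: chloromethyl methyl ether, COCCl
Why: Williamson-type O-alkylation of the phenol gives the MOM acetal, which later directs metalation and can be removed by acid in the presence of benzyl ethers.

**Step 2**
Reactants: 2 1-(benzyloxy)-3-(methoxymethoxy)benzene
Product: 4 1-(benzyloxy)-2-iodo-3-(methoxymethoxy)benzene, via aryllithium 3 (not isolated)
Conditions: n-BuLi, THF, 0 °C; then I2, −78 °C → rt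
Reagents that add atoms: iodine, II
Why: Directed ortho-metalation, in which OMOM and OBn cooperatively steer n-BuLi to the carbon between them, followed by a cold iodine quench that should trap the aryllithium before benzylic metalation or anion translocation of the benzyl ether can compete.

**Step 3**
Reactants: 4 1-(benzyloxy)-2-iodo-3-(methoxymethoxy)benzene; 5 methyl undec-10-enoate
Product: 7 methyl 11-[2-(benzyloxy)-6-(methoxymethoxy)phenyl]undecanoate, via B-alkyl-9-BBN ester 6 (not isolated)
Conditions: 5, 9-BBN-H, THF, 0 °C → rt; then 4, Pd(OAc)2, SPhos, aq. K3PO4, THF, 65 °C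
Reagents that add atoms: none
Why: Anti-Markovnikov hydroboration of the terminal alkene with 9-BBN spares the ester, and B-alkyl Suzuki–Miyaura coupling with a bulky biarylphosphine–palladium catalyst should join the primary alkyl group to the di-ortho-substituted aryl iodide under phosphate base that leaves the ester, MOM and benzyl groups intact.

**Step 4**
Reactants: 7 methyl 11-[2-(benzyloxy)-6-(methoxymethoxy)phenyl]undecanoate; 8 methyl 3,5-dioxohexanoate
Product: 10 methyl 17-[2-(benzyloxy)-6-(methoxymethoxy)phenyl]-3,5,7-trioxoheptadecanoate, via trilithium trianion 9 (not isolated)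
Conditions: 8 (2.5 equiv), LDA (7.6 equiv), THF, 0 °C; then 7, −78 → 0 °C; AcOH quench
Reagents that add atoms: none
Why: Polyanion acylation (Claisen-type condensation), in which the terminal C6 carbanion of the trianion, formed last and least stabilised, is the most nucleophilic site and attacks the ester carbonyl of 7, while the excess trianion takes up the acidic protons of the new triketo ester.

**Step 5**
Reactants: 10 methyl 17-[2-(benzyloxy)-6-(methoxymethoxy)phenyl]-3,5,7-trioxoheptadecanoate
Product: 12 11-[2-(benzyloxy)-6-(methoxymethoxy)phenyl]-1-(2,4,6-trihydroxyphenyl)undecan-1-one, via acylcyclohexanetrione 11 (not isolated)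
Conditions: Mg(OMe)2, MeOH, reflux; then cold 1 M HCl to pH 3
Reagents that add atoms: none
Why: Magnesium methoxide turns the triketo ester into a chelated polyenolate in which C6, the central carbon of the C5/C7 diketonate, adds to the ester carbonyl C1 and methoxide is expelled, a 6-exo-trig (enolexo) closure that forms the C1–C6 bond and the only new ring. The 2-acylcyclohexane-1,3,5-trione 11 so formed should tautomerise at once to the aromatic triol, held as its magnesium phenoxide until acidification. The closest known reaction type is the biomimetic Claisen (Dieckmann-type) cyclisation of 3,5,7-triketo esters to acylphloroglucinols, the laboratory counterpart of a type III polyketide synthase. No stereocentre is created. The selectivity needed is C6→C1 Claisen closure over C2→C7 aldol closure (which would give a resorcylate) and over O-acylation to a pyranone; it is secured by keeping C1 as a methyl ester in anhydrous methanolic Mg(OMe)2, where Mg2+ chelation favours C-acylation and the aldol and lactone pathways stay reversible while only the Claisen pathway ends in irreversible aromatisation. The MOM and benzyl ethers and the saturated decamethylene chain are inert to alkoxide.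

**Step 6**
Reactants: 12 11-[2-(benzyloxy)-6-(methoxymethoxy)phenyl]-1-(2,4,6-trihydroxyphenyl)undecan-1-one
Product: 13 11-[2-(benzyloxy)-6-(methoxymethoxy)phenyl]-1-[2,4,6-tris(benzyloxy)phenyl]undecan-1-one
Conditions: BnBr, K2CO3, cat. Bu4NI, DMF, 60 °C
Reagents that add atoms: benzyl bromide, BrCc1ccccc1
Why: Williamson ether synthesis in a polar aprotic solvent favours O- over C-alkylation of the phenoxides and, with excess benzyl bromide and heat, should also etherify the two hydrogen-bonded ortho hydroxyls, as it does for simple acylphloroglucinols.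

**Step 7**
Reactants: 13 11-[2-(benzyloxy)-6-(methoxymethoxy)phenyl]-1-[2,4,6-tris(benzyloxy)phenyl]undecan-1-one
Product: 14 11-[2-(benzyloxy)-6-hydroxyphenyl]-1-[2,4,6-tris(benzyloxy)phenyl]undecan-1-one
Conditions: cat. conc. HCl, MeOH/THF, 45 °C
Reagents that add atoms: none
Why: Acid-catalysed acetal exchange (methanolysis of the MOM ether) frees the resorcinol hydroxyl, while benzyl ethers and the hindered aryl ketone are stable to dilute HCl in methanol.

**Step 8**
Reactants: 14 11-[2-(benzyloxy)-6-hydroxyphenyl]-1-[2,4,6-tris(benzyloxy)phenyl]undecan-1-one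
Product: 15 3-(benzyloxy)-2-{11-oxo-11-[2,4,6-tris(benzyloxy)phenyl]undecyl}phenyl acetate
Conditions: Ac2O, pyridine, cat. DMAP, CH2Cl2, rt
Reagents that add atoms: acetic anhydride, CC(=O)OC(C)=O
Why: DMAP-catalysed O-acylation of the only free hydroxyl in the molecule places the acetyl group unambiguously on the resorcinol oxygen.

**Step 9**
Reactants: 15 3-(benzyloxy)-2-{11-oxo-11-[2,4,6-tris(benzyloxy)phenyl]undecyl}phenyl acetate
Product: 16 3-hydroxy-2-[11-oxo-11-(2,4,6-trihydroxyphenyl)undecyl]phenyl acetate
Conditions: H2 (1 atm), 10% Pd/C, EtOAc, rt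
Reagents that add atoms: none
Why: Catalytic hydrogenolysis of the four benzyl aryl ethers in neutral, non-nucleophilic ethyl acetate should leave the aryl acetate, the saturated chain and the electron-rich aryl ketone (a vinylogous acid) untouched.

**Compound list**
1 | 3-(benzyloxy)phenol | Oc1cccc(OCc2ccccc2)c1 | starting material
2 | 1-(benzyloxy)-3-(methoxymethoxy)benzene | COCOc1cccc(OCc2ccccc2)c1 | intermediate
3 | [2-(benzyloxy)-6-(methoxymethoxy)phenyl]lithium | [Li]c1c(OCOC)cccc1OCc1ccccc1 | intermediate
4 | 1-(benzyloxy)-2-iodo-3-(methoxymethoxy)benzene | COCOc1cccc(OCc2ccccc2)c1I | intermediate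
5 | methyl undec-10-enoate | C=CCCCCCCCCC(=O)OC | starting material
6 | methyl 11-(9-borabicyclo[3.3.1]nonan-9-yl)undecanoate | COC(=O)CCCCCCCCCCB1C2CCCC1CCC2 | intermediate
7 | methyl 11-[2-(benzyloxy)-6-(methoxymethoxy)phenyl]undecanoate | COC(=O)CCCCCCCCCCc1c(OCOC)cccc1OCc1ccccc1 | intermediate
8 | methyl 3,5-dioxohexanoate | COC(=O)CC(=O)CC(C)=O | starting material
9 | trilithium trianion of methyl 3,5-dioxohexanoate (deprotonated at C2, C4 and C6) | [Li+].[Li+].[Li+].COC(=O)[CH-]C(=O)[CH-]C(=O)[CH2-] | intermediate
10 | methyl 17-[2-(benzyloxy)-6-(methoxymethoxy)phenyl]-3,5,7-trioxoheptadecanoate | COC(=O)CC(=O)CC(=O)CC(=O)CCCCCCCCCCc1c(OCOC)cccc1OCc1ccccc1 | intermediate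
11 | 2-{11-[2-(benzyloxy)-6-(methoxymethoxy)phenyl]undecanoyl}cyclohexane-1,3,5-trione | COCOc1cccc(OCc2ccccc2)c1CCCCCCCCCCC(=O)C1C(=O)CC(=O)CC1=O | intermediate
12 | 11-[2-(benzyloxy)-6-(methoxymethoxy)phenyl]-1-(2,4,6-trihydroxyphenyl)undecan-1-one | COCOc1cccc(OCc2ccccc2)c1CCCCCCCCCCC(=O)c1c(O)cc(O)cc1O | intermediate
13 | 11-[2-(benzyloxy)-6-(methoxymethoxy)phenyl]-1-[2,4,6-tris(benzyloxy)phenyl]undecan-1-one | COCOc1cccc(OCc2ccccc2)c1CCCCCCCCCCC(=O)c1c(OCc2ccccc2)cc(OCc2ccccc2)cc1OCc1ccccc1 | intermediate
14 | 11-[2-(benzyloxy)-6-hydroxyphenyl]-1-[2,4,6-tris(benzyloxy)phenyl]undecan-1-one | Oc1cccc(OCc2ccccc2)c1CCCCCCCCCCC(=O)c1c(OCc2ccccc2)cc(OCc2ccccc2)cc1OCc1ccccc1 | intermediate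
15 | 3-(benzyloxy)-2-{11-oxo-11-[2,4,6-tris(benzyloxy)phenyl]undecyl}phenyl acetate | CC(=O)Oc1cccc(OCc2ccccc2)c1CCCCCCCCCCC(=O)c1c(OCc2ccccc2)cc(OCc2ccccc2)cc1OCc1ccccc1 | intermediate
16 | 3-hydroxy-2-[11-oxo-11-(2,4,6-trihydroxyphenyl)undecyl]phenyl acetate (CNP0111377.0) | CC(=O)Oc1cccc(O)c1CCCCCCCCCCC(=O)c1c(O)cc(O)cc1O | target

**Step count and risks**
Total step count: 9. Longest linear sequence: 9 steps (1 → 16); compounds 5 and 8 enter as purchased fragments.

Steps most likely to fail:

Step 4. Proton transfer may outrun C–C bond formation: the trianion can enolise the aliphatic ester or be quenched by the more acidic triketo ester as it forms, and the methoxide released may start premature cyclisation or retro-Claisen cleavage. The fallback sets out from 7 and returns at 10. Ester 7 would be converted with MeNHOMe·HCl and i-PrMgCl (THF, −20 °C) into the Weinreb amide N-methoxy-N-methyl-11-[2-(benzyloxy)-6-(methoxymethoxy)phenyl]undecanamide F1. F1 would then be added to trianion 9 (THF, −78 → 0 °C). The magnesium- or lithium-chelated tetrahedral adduct should survive until the acidic quench, so that no alkoxide is liberated and no ketone is exposed to the polyanion, and collapse on work-up should give 10.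

Step 5. The polyenolate may close in the wrong mode: aldol addition of C2 to the C7 ketone with dehydration to a resorcylate, O-acylation to a pyranone, or methanolytic chain cleavage. The fallback abandons ring construction, sets out from 7 and returns at 13. Ester 7 would be reduced with DIBAL-H (CH2Cl2, −78 °C) to the aldehyde 11-[2-(benzyloxy)-6-(methoxymethoxy)phenyl]undecanal F2. In parallel, commercial 1,3,5-tris(benzyloxy)benzene would be brominated with NBS (CH2Cl2, −20 °C) to 2-bromo-1,3,5-tris(benzyloxy)benzene F3, which on bromine–lithium exchange (n-BuLi, THF, −78 °C) should give [2,4,6-tris(benzyloxy)phenyl]lithium F4. Addition of F4 to F2 at −78 °C should furnish the racemic carbinol 11-[2-(benzyloxy)-6-(methoxymethoxy)phenyl]-1-[2,4,6-tris(benzyloxy)phenyl]undecan-1-ol F5. Dess–Martin oxidation (NaHCO3, CH2Cl2) would then give ketone 13, with the phloroglucinol already benzylated.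

Step 6. The ambident phloroglucinolate may be benzylated at ring carbon instead of oxygen, and etherification of the two chelated ortho hydroxyls may stop short. The fallback replaces alkylation by hard O-acylation, sets out from 12 and returns at 16. Treatment of 12 with CbzCl, Et3N and cat. DMAP (CH2Cl2, 0 °C) should give the tris(benzyl carbonate) 2-{11-[2-(benzyloxy)-6-(methoxymethoxy)phenyl]undecanoyl}benzene-1,3,5-triyl tribenzyl tricarbonate F6. MOM removal with HCl in dioxane containing a little methanol (0 °C) would give the phenol 2-{11-[2-(benzyloxy)-6-hydroxyphenyl]undecanoyl}benzene-1,3,5-triyl tribenzyl tricarbonate F7. Acetylation with Ac2O/pyridine would give 3-(benzyloxy)-2-{11-oxo-11-[2,4,6-tris(benzyloxycarbonyloxy)phenyl]undecyl}phenyl acetate F8. Hydrogenolysis (H2, Pd/C, EtOAc) should then remove the three carbonates and the benzyl ether together to give 16.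

**Further compounds**
F1 | step 4 | N-methoxy-N-methyl-11-[2-(benzyloxy)-6-(methoxymethoxy)phenyl]undecanamide | CON(C)C(=O)CCCCCCCCCCc1c(OCOC)cccc1OCc1ccccc1
F2 | step 5 | 11-[2-(benzyloxy)-6-(methoxymethoxy)phenyl]undecanal | O=CCCCCCCCCCCc1c(OCOC)cccc1OCc1ccccc1
F3 | step 5 | 2-bromo-1,3,5-tris(benzyloxy)benzene | Brc1c(OCc2ccccc2)cc(OCc2ccccc2)cc1OCc1ccccc1
F4 | step 5 | [2,4,6-tris(benzyloxy)phenyl]lithium | [Li]c1c(OCc2ccccc2)cc(OCc2ccccc2)cc1OCc1ccccc1
F5 | step 5 | 11-[2-(benzyloxy)-6-(methoxymethoxy)phenyl]-1-[2,4,6-tris(benzyloxy)phenyl]undecan-1-ol (racemic) | COCOc1cccc(OCc2ccccc2)c1CCCCCCCCCCC(O)c1c(OCc2ccccc2)cc(OCc2ccccc2)cc1OCc1ccccc1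
F6 | step 6 | 2-{11-[2-(benzyloxy)-6-(methoxymethoxy)phenyl]undecanoyl}benzene-1,3,5-triyl tribenzyl tricarbonate | COCOc1cccc(OCc2ccccc2)c1CCCCCCCCCCC(=O)c1c(OC(=O)OCc2ccccc2)cc(OC(=O)OCc2ccccc2)cc1OC(=O)OCc1ccccc1
F7 | step 6 | 2-{11-[2-(benzyloxy)-6-hydroxyphenyl]undecanoyl}benzene-1,3,5-triyl tribenzyl tricarbonate | Oc1cccc(OCc2ccccc2)c1CCCCCCCCCCC(=O)c1c(OC(=O)OCc2ccccc2)cc(OC(=O)OCc2ccccc2)cc1OC(=O)OCc1ccccc1
F8 | step 6 | 3-(benzyloxy)-2-{11-oxo-11-[2,4,6-tris(benzyloxycarbonyloxy)phenyl]undecyl}phenyl acetate | CC(=O)Oc1cccc(OCc2ccccc2)c1CCCCCCCCCCC(=O)c1c(OC(=O)OCc2ccccc2)cc(OC(=O)OCc2ccccc2)cc1OC(=O)OCc1ccccc1
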